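**Plan**
1. Retrosynthesis: the O6–benzyl bond is cut last. Ring B is then cut at C1'–C2', C2'–C3' and C5'–C6', giving cyclobutenone (C2' with its oxygen, C3', C4', C5') and a chromone with a methoxyethynyl group on C2 (C1', C6' and the 6'-methoxyl).
2. Enabling feature: ring B is a resorcinol monomethyl ether whose only carbon substituent sits on the carbon between the two oxygens (C1' flanked by C2'–OH and C6'–OMe; C3', C4', C5' carry hydrogen). This is the pattern a vinylketene/alkoxyalkyne benzannulation delivers.
3. Further cuts: C2–C(sp) (thioether/stannane cross-coupling), O1–C2 and C2–C3 of ring C (CS2 annulation of an o-hydroxyacetophenone), the ring A C6–O bond (persulfate oxidation) and the acetyl C–C bond (Friedel–Crafts).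
4. Forward order: ring A is bought as 3,4,5-trimethoxyphenol and fully oxygenated, ring C is closed on it, the ynol ether is attached, ring B is grown in one thermal operation, and the benzyl group is removed.
5. Stereochemistry: the target has no stereocentre and no axis that must be set. Which ring B oxygen is methylated is fixed by origin (alkyne OMe versus ketene C=O).

Key step: step 11

**Step 1**
Reactants: 1 3,4,5-trimethoxyphenol
Product: 2 1,2,3,5-tetramethoxybenzene
Conditions: MeI, K2CO3, acetone, reflux
Reagents that add atoms: iodomethane, CI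
Why: Williamson O-methylation of the only acidic site of 1 should be clean.

**Step 2**
Reactants: 2 1,2,3,5-tetramethoxybenzene
Product: 4 1-(2-hydroxy-3,4,6-trimethoxyphenyl)ethan-1-one, via tetramethoxyacetophenone 3 (not isolated)
Conditions: AcCl, AlCl3, Et2O, 0 °C to rt; aq. HCl
Reagents that add atoms: acetyl chloride, CC(Cl)=O
Why: Friedel–Crafts acylation at one of the two equivalent free positions gives 3, and AlCl3 held by the new carbonyl then cleaves the more crowded ortho methoxyl (flanked by acetyl and a second methoxyl) in a standard acylation/ortho-demethylation.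

**Step 3**
Reactants: 4 1-(2-hydroxy-3,4,6-trimethoxyphenyl)ethan-1-one
Product: 6 1-(2,5-dihydroxy-3,4,6-trimethoxyphenyl)ethan-1-one, via aryl sulfate 5 (not isolated)
Conditions: K2S2O8, aq. NaOH, 15–20 °C; then aq. HCl, 85 °C, under N2
Reagents that add atoms: potassium peroxodisulfate, [K+].[K+].[O-]S(=O)(=O)OOS(=O)(=O)[O-]
Why: In this Elbs persulfate oxidation the phenoxide attacks the peroxide oxygen through its para carbon, the only unsubstituted ring position, and acid hydrolysis of sulfate 5 should free the hydroquinone, with unreacted 4 recovered for recycling.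

**Step 4**
Reactants: 6 1-(2,5-dihydroxy-3,4,6-trimethoxyphenyl)ethan-1-one
Product: 7 1-[3-(benzyloxy)-6-hydroxy-2,4,5-trimethoxyphenyl]ethan-1-one
Conditions: BnBr (1.05 equiv), K2CO3, acetone, reflux, under N2
Reagents that add atoms: benzyl bromide, BrCc1ccccc1
Why: This Williamson etherification should be selective for the C5 hydroxyl, because the C2 hydroxyl is hydrogen-bonded to the acetyl carbonyl and is the less nucleophilic under weak-base conditions.

**Step 5**
Reactants: 7 1-[3-(benzyloxy)-6-hydroxy-2,4,5-trimethoxyphenyl]ethan-1-one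
Product: 9 6-(benzyloxy)-4-hydroxy-5,7,8-trimethoxy-2H-chromene-2-thione, via keto dithioate 8 (not isolated)
Conditions: KOtBu (3.5 equiv), CS2, THF, 0 °C to rt; then cold aq. HCl
Reagents that add atoms: carbon disulfide, S=C=S
Why: Claisen-type condensation of the ketone enolate with CS2 gives 8, and on acidification the neighbouring phenol adds to the thiocarbonyl carbon with loss of H2S (6-exo-trig addition–elimination), the standard route from o-hydroxyacetophenones to 4-hydroxychromene-2-thiones.

**Step 6**
Reactants: 9 6-(benzyloxy)-4-hydroxy-5,7,8-trimethoxy-2H-chromene-2-thione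
Product: 10 6-(benzyloxy)-5,7,8-trimethoxy-2-(methylsulfanyl)-4H-chromen-4-one
Conditions: MeI, K2CO3, acetone, reflux
Reagents that add atoms: iodomethane, CI
Why: SN2 alkylation of the ambident anion at its soft sulfur end should fix the chromone tautomer as the 2-methylsulfanyl vinylogous thioester.

**Step 7**
Reactants: 11 chloroacetaldehyde dimethyl acetal
Product: 13 tributyl(methoxyethynyl)stannane, via lithium methoxyacetylide 12 (not isolated)
Conditions: LiNEt2 (3.1 equiv, from n-BuLi and Et2NH), THF, 0 °C; then Bu3SnCl, −78 °C to rt; Kugelrohr distillation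
Reagents that add atoms: tributyltin chloride, CCCC[Sn](Cl)(CCCC)CCCC
Why: Twofold amide-induced elimination from the chloroacetal and deprotonation give 12 in the flask, and stannylation of a lithium acetylide with Bu3SnCl is routine and avoids handling volatile methoxyacetylene.

**Step 8**
Reactants: 10 6-(benzyloxy)-5,7,8-trimethoxy-2-(methylsulfanyl)-4H-chromen-4-one; 13 tributyl(methoxyethynyl)stannane
Product: 14 6-(benzyloxy)-5,7,8-trimethoxy-2-(methoxyethynyl)-4H-chromen-4-one
Conditions: Pd(PPh3)4 (5 mol %), CuTC [Cu(O2C-2-C4H3S), 2 equiv], 13 (1.5 equiv), THF, 50 °C, Ar; filtration through Et3N-deactivated silica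
Reagents that add atoms: none
Why: In this organostannane variant of the Liebeskind–Srogl coupling the monovalent copper carboxylate activates the C2–SMe bond towards oxidative addition to zerovalent palladium and removes thiolate as CuSMe, and the neutral, base-free medium should spare the acid-sensitive ynol ether.

**Step 9**
Reactants: 15 3-oxocyclobutane-1-carboxylic acid
Product: 16 3-bromocyclobutan-1-one
Conditions: HgO, Br2, MgSO4, CH2Cl2, reflux
Reagents that add atoms: bromine, BrBr
Why: Hunsdiecker bromodecarboxylation in the Cristol–Firth variant (a radical chain) is the established way to this β-bromo ketone.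

**Step 10**
Reactants: 16 3-bromocyclobutan-1-one
Product: 17 cyclobut-2-en-1-one
Conditions: n-Bu3N, neat, rt, reduced pressure, product trapped at −78 °C and kept cold as a toluene solution
Reagents that add atoms: none
Why: E1cB dehydrobromination of the β-bromo ketone by a tertiary amine should work because the volatile, polymerisation-prone enone is distilled from the ammonium salt as it forms.

**Step 11**
Reactants: 14 6-(benzyloxy)-5,7,8-trimethoxy-2-(methoxyethynyl)-4H-chromen-4-one; 17 cyclobut-2-en-1-one
Product: 22 6-(benzyloxy)-2-(2-hydroxy-6-methoxyphenyl)-5,7,8-trimethoxy-4H-chromen-4-one, via vinylketene 18 (not isolated), via vinylcyclobutenone 19 (not isolated), via dienylketene 20 (not isolated), via cyclohexadienone 21 (not isolated)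
Conditions: 17 (3 equiv, in portions), toluene, BHT (trace), sealed tube, 80 °C then 110 °C
Reagents that add atoms: none
Why: Proposed new method: heating opens 17 by 4π-electrocyclic ring opening to vinylketene 18, whose carbonyl carbon is attacked by the alkyne carbon of 14 remote from oxygen in a [2+2] cycloaddition that forms C1'–C2' and C5'–C6' and gives 19; 19 reopens to dienylketene 20, and ring B closes by thermal disrotatory 6π-electrocyclisation (C2'–C3') to cyclohexadienone 21, which tautomerises to the phenol. The closest known reaction type is the Danheiser benzannulation of cyclobutenones with alkoxyalkynes to 2-substituted resorcinol monoethers, which has not been shown for an ynol ether conjugated to a chromone. No stereocentre is present in 22, and the one in 19 is transient. The step needs regioselectivity in the [2+2] event, secured by the methoxyl group, which makes the chromone-bearing alkyne carbon the nucleophilic terminus, so that the ketene-derived hydroxyl and the methoxyl become the two ortho neighbours of C1'. It also needs chemoselectivity for the alkyne over the chromone C2–C3 double bond, secured because the ynol ether is the only electron-rich π bond in 14. Conjugation to the chromone (a vinylogous ester) lowers the nucleophilicity of the ynol ether, but the donor oxygen still polarises it in the required sense, and a methyl ynol ether cannot fragment by retro-ene loss of an alkene, so it should survive the longer heating that a slower cycloaddition may need.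

**Step 12**
Reactants: 22 6-(benzyloxy)-2-(2-hydroxy-6-methoxyphenyl)-5,7,8-trimethoxy-4H-chromen-4-one
Product: 23 6,2'-dihydroxy-5,7,8,6'-tetramethoxyflavone, that is 6-hydroxy-2-(2-hydroxy-6-methoxyphenyl)-5,7,8-trimethoxy-4H-chromen-4-one
Conditions: H2 (1 atm), Pd/C (10 wt %), EtOAc–MeOH, rt
Reagents that add atoms: none
Why: Catalytic hydrogenolysis of the benzyl aryl ether at one atmosphere and room temperature should leave the chromone C2–C3 double bond, the methyl ethers and the free phenol untouched.

**Compound list**
1 | 3,4,5-trimethoxyphenol | COc1cc(O)cc(OC)c1OC | starting material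
2 | 1,2,3,5-tetramethoxybenzene | COc1cc(OC)c(OC)c(OC)c1 | intermediate
3 | 1-(2,3,4,6-tetramethoxyphenyl)ethan-1-one (tetramethoxyacetophenone) | CC(=O)c1c(OC)c(OC)c(OC)cc1OC | intermediate
4 | 1-(2-hydroxy-3,4,6-trimethoxyphenyl)ethan-1-one | CC(=O)c1c(O)c(OC)c(OC)cc1OC | intermediate
5 | potassium 3-acetyl-4-hydroxy-2,5,6-trimethoxyphenyl sulfate (aryl sulfate) | CC(=O)c1c(O)c(OC)c(OC)c(OS(=O)(=O)[O-])c1OC.[K+] | intermediate
6 | 1-(2,5-dihydroxy-3,4,6-trimethoxyphenyl)ethan-1-one | CC(=O)c1c(O)c(OC)c(OC)c(O)c1OC | intermediate
7 | 1-[3-(benzyloxy)-6-hydroxy-2,4,5-trimethoxyphenyl]ethan-1-one | CC(=O)c1c(O)c(OC)c(OC)c(OCc2ccccc2)c1OC | intermediate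
8 | dipotassium 3-[3-(benzyloxy)-2,4,5-trimethoxy-6-oxidophenyl]-3-oxopropanedithioate (keto dithioate) | [K+].[K+].[O-]c1c(OC)c(OC)c(OCc2ccccc2)c(OC)c1C(=O)CC(=S)[S-] | intermediate
9 | 6-(benzyloxy)-4-hydroxy-5,7,8-trimethoxy-2H-chromene-2-thione | S=c1cc(O)c2c(OC)c(OCc3ccccc3)c(OC)c(OC)c2o1 | intermediate
10 | 6-(benzyloxy)-5,7,8-trimethoxy-2-(methylsulfanyl)-4H-chromen-4-one | CSc1cc(=O)c2c(OC)c(OCc3ccccc3)c(OC)c(OC)c2o1 | intermediate
11 | chloroacetaldehyde dimethyl acetal (2-chloro-1,1-dimethoxyethane) | COC(CCl)OC | starting material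
12 | lithium methoxyacetylide | [Li]C#COC | intermediate
13 | tributyl(methoxyethynyl)stannane | CCCC[Sn](CCCC)(CCCC)C#COC | intermediate
14 | 6-(benzyloxy)-5,7,8-trimethoxy-2-(methoxyethynyl)-4H-chromen-4-one | COC#Cc1cc(=O)c2c(OC)c(OCc3ccccc3)c(OC)c(OC)c2o1 | intermediate
15 | 3-oxocyclobutane-1-carboxylic acid | O=C1CC(C(=O)O)C1 | starting material
16 | 3-bromocyclobutan-1-one | O=C1CC(Br)C1 | intermediate
17 | cyclobut-2-en-1-one | O=C1C=CC1 | intermediate
18 | buta-1,3-dien-1-one (vinylketene) | C=CC=C=O | intermediate
19 | 6-(benzyloxy)-5,7,8-trimethoxy-2-(2-methoxy-4-oxo-3-vinylcyclobut-1-en-1-yl)-4H-chromen-4-one (vinylcyclobutenone, racemic) | COC1=C(c2cc(=O)c3c(OC)c(OCc4ccccc4)c(OC)c(OC)c3o2)C(=O)C1C=C | intermediate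
20 | (3E)-2-[6-(benzyloxy)-5,7,8-trimethoxy-4-oxo-4H-chromen-2-yl]-3-methoxyhexa-1,3,5-trien-1-one (dienylketene, ketene and vinyl cis) | O=C=C(c1cc(=O)c2c(OC)c(OCc3ccccc3)c(OC)c(OC)c2o1)/C(OC)=C\C=C | intermediate
21 | 6-(benzyloxy)-5,7,8-trimethoxy-2-(2-methoxy-6-oxocyclohexa-1,3-dien-1-yl)-4H-chromen-4-one (cyclohexadienone) | O=C1CC=CC(OC)=C1c1cc(=O)c2c(OC)c(OCc3ccccc3)c(OC)c(OC)c2o1 | intermediate
22 | 6-(benzyloxy)-2-(2-hydroxy-6-methoxyphenyl)-5,7,8-trimethoxy-4H-chromen-4-one | COc1cccc(O)c1-c1cc(=O)c2c(OC)c(OCc3ccccc3)c(OC)c(OC)c2o1 | intermediate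
23 | 6,2'-dihydroxy-5,7,8,6'-tetramethoxyflavone | COc1cccc(O)c1-c1cc(=O)c2c(OC)c(O)c(OC)c(OC)c2o1 | target

**Step count**
Total: 12 steps. Longest linear sequence: 9 steps (steps 1–6, 8, 11, 12, from 3,4,5-trimethoxyphenol). The stannane (step 7) and cyclobutenone (steps 9–10) are side branches.

**Steps most likely to fail**

Step 11. Capture of the vinylketene by the electron-poor ynol ether may be too slow to compete with oligomerisation of cyclobutenone. The product phenol may also be O-acylated by excess ketene, and the intermediate vinylcyclobutenone may stall before the second ring opening. The fallback is a Baker–Venkataraman sequence with ring B preformed, known chemistry throughout, which sets out from acetophenone 7 and rejoins the route at target 23. Commercial 2-hydroxy-6-methoxybenzoic acid is benzylated on both oxygens (BnBr, K2CO3, DMF) to benzyl 2-(benzyloxy)-6-methoxybenzoate F1. Saponification (KOH, aq. EtOH, reflux) gives 2-(benzyloxy)-6-methoxybenzoic acid F2, and (COCl)2 with catalytic DMF in CH2Cl2 gives 2-(benzyloxy)-6-methoxybenzoyl chloride F3. O-Acylation of 7 with F3 (pyridine, DMAP) should give 2-acetyl-4-(benzyloxy)-3,5,6-trimethoxyphenyl 2-(benzyloxy)-6-methoxybenzoate F4. KOH in pyridine at 50 °C moves the aroyl group from oxygen to the acetyl carbon and gives 1-[3-(benzyloxy)-6-hydroxy-2,4,5-trimethoxyphenyl]-3-[2-(benzyloxy)-6-methoxyphenyl]propane-1,3-dione F5. Cyclodehydration (AcOH, catalytic H2SO4, 60 °C) closes ring C to 6-(benzyloxy)-2-[2-(benzyloxy)-6-methoxyphenyl]-5,7,8-trimethoxy-4H-chromen-4-one F6. Hydrogenolysis of both benzyl ethers (H2, Pd/C) gives 23.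

Step 8. Alkynyl transfer from tin may be slow at the vinylogous thioester. The ynol ether may also be protodestannylated or hydrated under the copper/palladium conditions or on silica. The fallback replaces the metal-catalysed coupling by a vinylic addition–elimination, sets out from 10 and returns at 14. Oxidation of 10 with mCPBA (2.2 equiv, CH2Cl2, 0 °C) gives 6-(benzyloxy)-5,7,8-trimethoxy-2-(methylsulfonyl)-4H-chromen-4-one F7, in which C2 is a strong acceptor carrying a good leaving group. Acetylide 12, generated as in step 7, is transmetallated with ZnCl2 to chloro(methoxyethynyl)zinc F8. Adding F8 to F7 in THF at −40 °C to rt should give 14 by attack at C2 and loss of methanesulfinate. This route uses no tin, no copper thiolate and no palladium.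

Step 3. Conversion in the persulfate oxidation is typically incomplete, and the hydroquinone may be over-oxidised to the quinone during the oxidation or work-up. The fallback introduces the oxygen through a formyl group, sets out from 4 and returns at 6. Duff formylation (hexamethylenetetramine, CF3CO2H, 80 °C; aq. HCl) at the only free ring position gives 3-acetyl-4-hydroxy-2,5,6-trimethoxybenzaldehyde F9. Dakin oxidation of this p-hydroxybenzaldehyde (H2O2, aq. NaOH, 0 °C to rt) passes through 3-acetyl-4-hydroxy-2,5,6-trimethoxyphenyl formate F10, which is hydrolysed in the same pot to 6.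

**Further compounds**
F1 | step 11 | benzyl 2-(benzyloxy)-6-methoxybenzoate | COc1cccc(OCc2ccccc2)c1C(=O)OCc1ccccc1
F2 | step 11 | 2-(benzyloxy)-6-methoxybenzoic acid | COc1cccc(OCc2ccccc2)c1C(=O)O
F3 | step 11 | 2-(benzyloxy)-6-methoxybenzoyl chloride | COc1cccc(OCc2ccccc2)c1C(Cl)=O
F4 | step 11 | 2-acetyl-4-(benzyloxy)-3,5,6-trimethoxyphenyl 2-(benzyloxy)-6-methoxybenzoate | CC(=O)c1c(OC(=O)c2c(OC)cccc2OCc2ccccc2)c(OC)c(OC)c(OCc2ccccc2)c1OC
F5 | step 11 | 1-[3-(benzyloxy)-6-hydroxy-2,4,5-trimethoxyphenyl]-3-[2-(benzyloxy)-6-methoxyphenyl]propane-1,3-dione | O=C(CC(=O)c1c(OC)cccc1OCc1ccccc1)c1c(O)c(OC)c(OC)c(OCc2ccccc2)c1OC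
F6 | step 11 | 6-(benzyloxy)-2-[2-(benzyloxy)-6-methoxyphenyl]-5,7,8-trimethoxy-4H-chromen-4-one | COc1cccc(OCc2ccccc2)c1-c1cc(=O)c2c(OC)c(OCc3ccccc3)c(OC)c(OC)c2o1
F7 | step 8 | 6-(benzyloxy)-5,7,8-trimethoxy-2-(methylsulfonyl)-4H-chromen-4-one | CS(=O)(=O)c1cc(=O)c2c(OC)c(OCc3ccccc3)c(OC)c(OC)c2o1
F8 | step 8 | chloro(methoxyethynyl)zinc | COC#C[Zn]Cl
F9 | step 3 | 3-acetyl-4-hydroxy-2,5,6-trimethoxybenzaldehyde | CC(=O)c1c(O)c(OC)c(OC)c(C=O)c1OC
F10 | step 3 | 3-acetyl-4-hydroxy-2,5,6-trimethoxyphenyl formate | CC(=O)c1c(O)c(OC)c(OC)c(OC=O)c1OC
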